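Amounts opened the meeting. The winter chemist reported free monomer at 4.37 mM after 4.00 h, and the midnight chemist 4.80 mM after 5.00 h, from charges of 23 mM and 120 mM.

| setting | winter | midnight | green | amber |
|---|---|---|---|---|
| free monomer | 23 mM | 120 mM | 20 mM | 80 mM |
| pre-initiator | 1 mM | 1 mM | 1.0 mM | 1.0 mM |
| remark | run made earlier | run made earlier |  |  |
| time |  |  | 10 h | 10 h |

| run | time / h | monomer in chains / % | free monomer / % |
|---|---|---|---|
| winter | 1.33 | 62 | 18 |
| winter | 3.00 | 67 | 17 |
| winter | 4.00 | 61 | 19 |
| winter | 6.00 | 54 | 20 |
| winter | 8.00 | 49 | 23 |
| midnight | 0.667 | 81 | 12 |
| midnight | 2.00 | 88 | 5 |
| midnight | 3.00 | 90 | 5 |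
| midnight | 5.00 | 86 | 4 |
| midnight | 8.00 | 84 | 2 |

(standard deviation of a reading: 2 percentage points)

- the average divides the monomer in chains by the number of chains begun, living and dead together
- the analysis behind the earlier runs scatters by 2 percentage points, standard deviation
- the earlier runs do not show the number of chains; that part of a forecast is a guess

* which of the two ends with the longer chains by the average number of monomer units in a chain (chains begun, living or dead) ("neither" if they lie within 10 %) (green / amber / neither)
* average number of monomer units in a chain (chains begun, living or dead) at the end, green
* average number of monomer units in a chain (chains begun, living or dead) at the end, amber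

The winter chemist took the mean of those two readings, 4.58 mM, as a floor for c(free monomer) while chains stand, the equilibrium monomer concentration. The midnight chemist objected that her last reading is 2 %, but conceded that a scatter of 2 percentage points covers the step from 4 %.

The winter chemist then turned to the balance. His last reading leaves 28.0 % of the charge in neither column, and over 8.00 h that gives 0.805 mM h⁻¹. The meeting named this the drain, the amount per hour leaving for something unseen while c(free monomer) stands at the floor. Midnight's gap at 8.00 h exceeds what the drain takes in that time by 8.63 % of its charge, which the midnight chemist booked as an early loss, scaled with the charge.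

My own reckoning joins the two ends: chains hold the charge less the floor, less the drain over 10 h, less the early loss. Green, charged near winter, whose whole gap went into the drain, takes no early term and holds 7.37 mM, while amber holds 60.5 mM. Guessing one chain per pre-initiator charged gives 7.37 and 60.5 units, so amber is longer.

The forecast has other numbers, 9 and 65 units: “Amber is clearly longer”.

The flasks give 6.84 units in green and 63.6 in amber, so amber ends longer.

    free monomer + initiator → living end + monomer in chains (k = 3.50 L mol⁻¹ min⁻¹)
    free monomer → uncatalysed product (k = 0.00270 min⁻¹)
    pre-initiator → initiator (k = 0.0110 min⁻¹)
    free monomer + living end → monomer in chains + living end, rate k4*[living end]*[free monomer] (k = 390 L mol⁻¹ min⁻¹)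
    monomer in chains + living end → free monomer + living end, rate k5*[living end] as long as [monomer in chains] is above zero (k = 1.80 min⁻¹)

Amber's neighbour, the same flask with 2.5 mM of pre-initiator, gets 24.2 units from the reckoned amber store under the same guess, and the flask gives 26.0. Amber is not at rest at 10 h: free monomer stands at 5.73 %, as at 5.00 h, while monomer in chains goes from 83.8 % to 79.1 %. Reckoned at the drain, amber's 63.3 mM in chains last 78.6 h, less than the 90.0 h that follow. At 100 h amber holds 0 % in chains, 97.3 % uncatalysed product and 2.66 % free monomer, and its average length is 0.00171.

The earlier runs and the new flask were generated by integration for substances that don't exist; the scatter is artificial.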